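The route rests on cutting the bond between the benzylic carbon on benzene ring A and the next methylene of the twelve-membered lactone ring B, an unfunctionalised CH2–CH2 pair that can be read as a hydrogenated alkene. That alkene is made by a Ramberg–Bäcklund reaction, which in one operation excises SO2 from a benzylic sulfone, forms the C–C bond and contracts a thirteen-membered ring to ring B. The precursor is the (R)-configured thirteen-membered sulfone lactone of an O-benzyl, O-methyl orsellinate, its sulfur joining the benzylic carbon to the hexamethylene chain. Lasiodiplodin then receives pyran ring C and furan ring D by an o-quinone methide cycloaddition.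

Key step: step 10

Assumption: aminomethylation of lasiodiplodin (step 12) is taken to occur at the ring carbon between the phenolic carbon and the chain-bearing carbon (ortho to OH, para to OMe); alkene 18 is drawn E, although its geometry is irrelevant after step 11.

Step 1
Reactants: 1 ethyl orsellinate
Product: 2 ethyl 4-(benzyloxy)-2-hydroxy-6-methylbenzoate
Conditions: BnBr (1.05 equiv), K2CO3, acetone, reflux
Reagents that add atoms: benzyl bromide, BrCc1ccccc1
Why: Williamson etherification is para-selective because the 2-OH is held in a hydrogen bond to the ester carbonyl while the 4-OH is free; the benzyl ether later keeps the phenol silent in step 10 and is removed in step 11.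

Step 2
Reactants: 2 ethyl 4-(benzyloxy)-2-hydroxy-6-methylbenzoate
Product: 3 ethyl 4-(benzyloxy)-2-methoxy-6-methylbenzoate
Conditions: MeI (excess), K2CO3, DMF, 50 °C
Reagents that add atoms: iodomethane, CI
Why: Williamson O-methylation of the remaining chelated phenol under more forcing conditions, to which the benzyl ether and the hindered ester are inert.

Step 3
Reactants: 3 ethyl 4-(benzyloxy)-2-methoxy-6-methylbenzoate
Product: 5 ethyl 4-(benzyloxy)-2-(chloromethyl)-6-methoxybenzoate, via lithiated toluate 4 (not isolated)
Conditions: LiN(i-Pr)2 (1.1 equiv), THF, −78 °C; then cannulated into C2Cl6 (2 equiv) in THF, −78 °C; sat. aq. NH4Cl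
Reagents that add atoms: hexachloroethane, ClC(Cl)(Cl)C(Cl)(Cl)Cl
Why: Lateral lithiation of the ortho-toluate gives an ester-stabilised benzylic carbanion, and inverse addition to excess C2Cl6 transfers Cl+ to it (electrophilic halogenation of a carbanion), which functionalises the methyl group without a radical bromination that the benzyl ether and the electron-rich ring would not tolerate.

Step 4
Reactants: 6 (S)-propylene oxide; 7 5-bromopent-1-ene
Product: 9 (2S)-oct-7-en-2-ol, via pent-4-enylmagnesium bromide 8 (not isolated)
Conditions: Mg, THF, rt; then CuI (10 mol%), 6, −30 → 0 °C; 1 M HCl work-up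
Reagents that add atoms: none
Why: CuI-catalysed SN2 opening of the epoxide by the Grignard reagent occurs at the unsubstituted carbon, so the (S) centre of the epoxide is carried over untouched as the carbinol centre.

Step 5
Reactants: 9 (2S)-oct-7-en-2-ol
Product: 10 S-[(7S)-7-hydroxyoctyl] ethanethioate
Conditions: AcSH (1.5 equiv), AIBN (cat.), toluene, 70 °C
Reagents that add atoms: thioacetic acid, CC(=O)S
Why: Radical thiol–ene addition of thioacetic acid to a terminal alkene is anti-Markovnikov and places sulfur on the terminal carbon, and the free secondary alcohol is a spectator in this radical chain.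

Step 6
Reactants: 5 ethyl 4-(benzyloxy)-2-(chloromethyl)-6-methoxybenzoate; 10 S-[(7S)-7-hydroxyoctyl] ethanethioate
Product: 12 ethyl 4-(benzyloxy)-2-({[(7S)-7-hydroxyoctyl]sulfanyl}methyl)-6-methoxybenzoate, via thiol 11 (not isolated)
Conditions: 10 (1.1 equiv), NaOEt (1.1 equiv), degassed EtOH, 0 °C; then 5, 0 °C → rt
Reagents that add atoms: none
Why: Ethoxide removes the acetyl group by acyl transfer and the resulting thiolate, far more nucleophilic than the free hydroxyl, displaces the benzylic chloride (SN2 thioether formation), while ethoxide in ethanol leaves the ethyl ester unchanged.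

Step 7
Reactants: 12 ethyl 4-(benzyloxy)-2-({[(7S)-7-hydroxyoctyl]sulfanyl}methyl)-6-methoxybenzoate
Product: 13 4-(benzyloxy)-2-({[(7S)-7-hydroxyoctyl]sulfanyl}methyl)-6-methoxybenzoic acid
Conditions: KOH (excess), EtOH/H2O, reflux; cold dilute HCl to pH 3
Reagents that add atoms: potassium hydroxide, [K+].[OH-]
Why: Forcing saponification of the 2,6-disubstituted benzoate (ester hydrolysis) gives the seco acid, and the sulfide, the aryl ethers and the carbinol centre are unaffected.

Step 8
Reactants: 13 4-(benzyloxy)-2-({[(7S)-7-hydroxyoctyl]sulfanyl}methyl)-6-methoxybenzoic acid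
Product: 14 (R)-configured 13-membered thioether lactone (ring: C(=O)–O–CH(CH3)–(CH2)6–S–CH2–arene; 4-OBn; 2-OMe)
Conditions: PPh3, DIAD, toluene (0.005 M, slow addition of 13), 0 °C → rt
Reagents that add atoms: none
Why: Mitsunobu macrolactonisation, in which the carboxylate displaces the activated secondary alcohol by SN2 at high dilution, inverts (S) to the (R) configuration of the target and closes the 13-membered ring; the hindrance of the acid is immaterial because it acts as the nucleophile.

Step 9
Reactants: 14 (R)-configured 13-membered thioether lactone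
Product: 15 (R)-configured 13-membered sulfone lactone (S,S-dioxide of 14)
Conditions: mCPBA (2.2 equiv), CH2Cl2, 0 °C → rt
Reagents that add atoms: mCPBA (3-chloroperoxybenzoic acid), OOC(=O)c1cccc(Cl)c1
Why: Sulfide-to-sulfone oxidation with two equivalents of peracid leaves the lactone, the aryl ethers and the stereocentre untouched.

Step 10
Reactants: 15 (R)-configured 13-membered sulfone lactone
Product: 18 (R)-O-benzyl-didehydrolasiodiplodin, via alpha-bromo sulfone 16 (not isolated), via episulfone 17 (not isolated)
Conditions: KOH/Al2O3, CBr2F2, t-BuOH/CH2Cl2, 5 °C → rt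
Reagents that add atoms: none
Why: Hydroxide removes the most acidic proton, on the benzylic carbon between the sulfonyl group and ring A, and the carbanion takes Br+ from CBr2F2 to give 16; deprotonation at the other alpha carbon then displaces bromide in a 1,3-elimination to episulfone 17, which loses SO2 in a cheletropic step and leaves the benzylic carbon and the first chain carbon joined as a styrenyl alkene. The closest known reaction type is the one-pot halogenative Ramberg–Bäcklund reaction of benzylic sulfones, including its use to contract macrocyclic sulfones to cycloalkenes and cyclophanes. Ring B is closed by ring contraction: the preformed 13-membered ring passes through a 3-exo-tet closure to the fused episulfone and becomes 12-membered when SO2 is expelled, so no macrocyclisation is asked of this step. No stereocentre is created, the alkene geometry (E expected for the conjugated styrene) is erased in step 11, and the remote (R) carbinol centre carries no acidic proton. Only chemoselectivity is needed, halogenation and elimination at the sulfone in preference to attack of hydroxide or of the sulfonyl carbanion on the lactone carbonyl: the two ortho substituents shield that carbonyl, closure of the three-membered ring is fast, the phenol is masked as its benzyl ether so that no phenoxide can be brominated or O-difluoromethylated, and difluorocarbene is consumed by the basic medium instead of the product alkene.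

Step 11
Reactants: 18 (R)-O-benzyl-didehydrolasiodiplodin
Product: 20 (R)-lasiodiplodin, via O-benzyllasiodiplodin 19 (not isolated)
Conditions: H2 (1 atm), Pd/C (palladium metal on carbon), EtOAc/EtOH, rt
Reagents that add atoms: none
Why: Heterogeneous hydrogenation saturates the styrenyl alkene and the same catalyst hydrogenolyses the benzyl ether; the lactone C–O bond is not benzylic and survives.

Step 12
Reactants: 20 (R)-lasiodiplodin
Product: 21 Mannich base: (R)-lasiodiplodin bearing a morpholin-4-ylmethyl group on the ring carbon between C–OH and the chain-bearing carbon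
Conditions: morpholine, 37% aq. CH2O, MeOH, reflux
Reagents that add atoms: formaldehyde, C=O; morpholine, C1COCCN1
Why: Mannich aminomethylation of a phenol goes ortho to OH, and of the two ortho carbons the one next to the chain is also para to the methoxy group, whereas the other is flanked by two oxygen substituents and lacks para-oxygen activation; the hindered lactone resists aminolysis.

Step 13
Reactants: 22 (4R)-4-benzyl-3-propanoyl-1,3-oxazolidin-2-one; 23 propargyl bromide
Product: 25 (4R)-4-benzyl-3-[(2S)-2-methylpent-4-ynoyl]-1,3-oxazolidin-2-one, via sodium enolate 24 (not isolated)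
Conditions: NaN(SiMe3)2, THF, −78 °C; then 23 (80 wt% in toluene), −78 → −40 °C
Reagents that add atoms: none
Why: Evans asymmetric alkylation, in which the chelated (Z)-enolate is alkylated on the face opposite the benzyl group of the (R)-auxiliary, sets the (S) methyl-bearing centre.

Step 14
Reactants: 25 (4R)-4-benzyl-3-[(2S)-2-methylpent-4-ynoyl]-1,3-oxazolidin-2-one
Product: 26 (2S)-2-methylpent-4-yn-1-ol
Conditions: LiBH4, H2O (1 equiv), Et2O, 0 °C
Reagents that add atoms: none
Why: Reductive cleavage of the N-acyl oxazolidinone with LiBH4 releases the primary alcohol without touching the stereocentre or the alkyne, and the auxiliary can be recovered.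

Step 15
Reactants: 26 (2S)-2-methylpent-4-yn-1-ol
Product: 28 (3S)-3,5-dimethyl-2,3-dihydrofuran, via exocyclic enol ether 27 (not isolated)
Conditions: NaNH2 (10 mol%), neat, 130 °C, product distilled out
Reagents that add atoms: none
Why: Base-catalysed cycloisomerisation (5-exo-dig addition of the alkoxide to the alkyne) gives the exocyclic enol ether, which the same base isomerises to the more substituted endocyclic enol ether; the stereocentre is not involved and the volatile product leaves the flask as it forms.

Step 16
Reactants: 21 Mannich base; 28 (3S)-3,5-dimethyl-2,3-dihydrofuran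
Product: 31 lasiodiplactone A, via ammonium iodide 29 (not isolated), via o-quinone methide 30 (not isolated)
Conditions: MeI (excess), 28 (3 equiv), toluene, 80 °C, sealed tube
Reagents that add atoms: none
Why: N-Methylation turns the amine into a leaving group whose thermal loss gives the o-quinone methide, which adds to the enol ether in an inverse-electron-demand hetero-Diels–Alder reaction (nucleophilic alkene carbon to the exocyclic CH2, quinone methide oxygen to the oxygen-bearing carbon); suprafacial addition makes the C/D ring fusion cis, and approach anti to the methyl group on the (S) centre of 28 should set C-3a and C-9a, the minor syn adduct being removed by chromatography.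

Compound list
1 | ethyl orsellinate (ethyl 2,4-dihydroxy-6-methylbenzoate) | CCOC(=O)c1c(C)cc(O)cc1O | starting material
2 | ethyl 4-(benzyloxy)-2-hydroxy-6-methylbenzoate | CCOC(=O)c1c(C)cc(OCc2ccccc2)cc1O | intermediate
3 | ethyl 4-(benzyloxy)-2-methoxy-6-methylbenzoate | CCOC(=O)c1c(C)cc(OCc2ccccc2)cc1OC | intermediate
4 | benzylic lithio derivative of 3 (lithiated toluate, not isolated) | CCOC(=O)c1c(C[Li])cc(OCc2ccccc2)cc1OC | intermediate
5 | ethyl 4-(benzyloxy)-2-(chloromethyl)-6-methoxybenzoate | CCOC(=O)c1c(CCl)cc(OCc2ccccc2)cc1OC | intermediate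
6 | (S)-propylene oxide | C[C@H]1CO1 | starting material
7 | 5-bromopent-1-ene | C=CCCCBr | starting material
8 | pent-4-enylmagnesium bromide (formed in the flask, not isolated) | C=CCCC[Mg]Br | intermediate
9 | (2S)-oct-7-en-2-ol | C[C@H](O)CCCCC=C | intermediate
10 | S-[(7S)-7-hydroxyoctyl] ethanethioate | C[C@H](O)CCCCCCSC(C)=O | intermediate
11 | (2S)-8-sulfanyloctan-2-ol (present as its sodium thiolate, not isolated) | C[C@H](O)CCCCCCS | intermediate
12 | ethyl 4-(benzyloxy)-2-({[(7S)-7-hydroxyoctyl]sulfanyl}methyl)-6-methoxybenzoate | CCOC(=O)c1c(CSCCCCCC[C@H](C)O)cc(OCc2ccccc2)cc1OC | intermediate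
13 | 4-(benzyloxy)-2-({[(7S)-7-hydroxyoctyl]sulfanyl}methyl)-6-methoxybenzoic acid | OC(=O)c1c(CSCCCCCC[C@H](C)O)cc(OCc2ccccc2)cc1OC | intermediate
14 | 13-membered thioether lactone, (R) at the carbinol carbon, 4-O-benzyl, 2-O-methyl | C[C@@H]1CCCCCCSCc2cc(OCc3ccccc3)cc(OC)c2C(=O)O1 | intermediate
15 | 13-membered benzylic sulfone lactone, (R), 4-O-benzyl, 2-O-methyl | C[C@@H]1CCCCCCS(=O)(=O)Cc2cc(OCc3ccccc3)cc(OC)c2C(=O)O1 | intermediate
16 | benzylic alpha-bromo sulfone of 15 (not isolated; configuration at CHBr undefined) | C[C@@H]1CCCCCCS(=O)(=O)C(Br)c2cc(OCc3ccccc3)cc(OC)c2C(=O)O1 | intermediate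
17 | episulfone (thiirane 1,1-dioxide fused to the 12-membered lactone, not isolated) | C[C@@H]1CCCCCC2C(c3cc(OCc4ccccc4)cc(OC)c3C(=O)O1)S2(=O)=O | intermediate
18 | (R)-O-benzyl-didehydrolasiodiplodin, (E)-alkene at the benzylic position | C[C@@H]1CCCCC/C=C/c2cc(OCc3ccccc3)cc(OC)c2C(=O)O1 | intermediate
19 | (R)-O-benzyllasiodiplodin (not isolated) | C[C@@H]1CCCCCCCc2cc(OCc3ccccc3)cc(OC)c2C(=O)O1 | intermediate
20 | (R)-lasiodiplodin | C[C@@H]1CCCCCCCc2cc(O)cc(OC)c2C(=O)O1 | intermediate
21 | Mannich base: (R)-lasiodiplodin with morpholin-4-ylmethyl between C–OH and the chain-bearing carbon | C[C@@H]1CCCCCCCc2c(CN3CCOCC3)c(O)cc(OC)c2C(=O)O1 | intermediate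
22 | (4R)-4-benzyl-3-propanoyl-1,3-oxazolidin-2-one | CCC(=O)N1[C@H](Cc2ccccc2)COC1=O | starting material
23 | propargyl bromide (3-bromoprop-1-yne) | C#CCBr | starting material
24 | sodium (Z)-enolate of 22 (not isolated) | C/C=C(\[O-])N1[C@H](Cc2ccccc2)COC1=O.[Na+] | intermediate
25 | (4R)-4-benzyl-3-[(2S)-2-methylpent-4-ynoyl]-1,3-oxazolidin-2-one | C#CC[C@H](C)C(=O)N1[C@H](Cc2ccccc2)COC1=O | intermediate
26 | (2S)-2-methylpent-4-yn-1-ol | C#CC[C@H](C)CO | intermediate
27 | (4S)-4-methyl-2-methylideneoxolane (not isolated) | C=C1C[C@H](C)CO1 | intermediate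
28 | (3S)-3,5-dimethyl-2,3-dihydrofuran | CC1=C[C@H](C)CO1 | intermediate
29 | N-methylmorpholinium iodide of 21 (not isolated) | C[C@@H]1CCCCCCCc2c(C[N+]3(C)CCOCC3)c(O)cc(OC)c2C(=O)O1.[I-] | intermediate
30 | o-quinone methide of lasiodiplodin (exocyclic CH2 next to the chain-bearing carbon, not isolated) | C[C@@H]1CCCCCCCC2=C(C(=O)O1)C(OC)=CC(=O)C2=C | intermediate
31 | lasiodiplactone A | COc1cc2c(c3c1C(=O)O[C@H](C)CCCCCCC3)C[C@H]1[C@H](C)CO[C@@]1(C)O2 | target

Total step count: 16. Longest linear sequence: 11 steps (steps 1–3, 6–12, then step 16).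

Steps most likely to fail

1. Step 10 (ring contraction). The sulfone may be halogenated twice at the benzylic carbon, the non-benzylic sulfonyl carbanion may acylate on the lactone carbonyl, or the macrocycle may resist closure of the episulfone. The fallback gives up sulfur extrusion and makes the same C–C bond by carbanion alkylation; it sets out from 9 and 3 and comes back at 19. Silylation of 9 (TBSCl, imidazole, DMF) should give tert-butyl(dimethyl){[(2S)-oct-7-en-2-yl]oxy}silane F1. Hydroboration with 9-borabicyclo[3.3.1]nonane should give 9-[(7S)-7-{[tert-butyl(dimethyl)silyl]oxy}octyl]-9-borabicyclo[3.3.1]nonane F2, oxidised with NaOH/H2O2 to (7S)-7-{[tert-butyl(dimethyl)silyl]oxy}octan-1-ol F3. I2, PPh3 and imidazole should convert it into tert-butyl{[(2S)-8-iodooctan-2-yl]oxy}dimethylsilane F4. Alkylation of lithiated toluate 4 (from 3, as in step 3) with F4 should give ethyl 4-(benzyloxy)-2-[(8S)-8-{[tert-butyl(dimethyl)silyl]oxy}nonyl]-6-methoxybenzoate F5. Desilylation (2 M HCl, EtOH, rt) should give ethyl 4-(benzyloxy)-2-[(8S)-8-hydroxynonyl]-6-methoxybenzoate F6, and saponification as in step 7 the seco acid 4-(benzyloxy)-2-[(8S)-8-hydroxynonyl]-6-methoxybenzoic acid F7. Mitsunobu macrolactonisation as in step 8 should close ring B with inversion to 19, which the conditions of step 11 turn into 20.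

2. Step 16 (cycloaddition). Facial discrimination by the single methyl group of 28 may be poor, so that the syn adduct forms in quantity. The fallback puts the two new centres under thermodynamic control; it sets out from 21 and 28 and comes back at 31. The cycloaddition is run as before and the mixture, containing the 3a,9a-bis-epimer of lasiodiplactone A F8, is treated with catalytic camphorsulfonic acid in CH2Cl2. Acid-catalysed reversible ionisation of the ketal lets C-3a and C-9a re-form while C-3 stays fixed. The cis-fused isomer with the C-3 methyl on the convex face, 31, should accumulate.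

3. Step 3 (benzylic chlorination). The chloride already formed may be deprotonated by carbanion still present and chlorinated a second time, or it may alkylate that carbanion to a bibenzyl. The fallback makes the benzylic carbon the sulfur nucleophile and joins the chain by radical addition; it sets out from 3 and 9 and comes back at 12. Lithiated toluate 4 (from 3, as in step 3) is quenched with S8 (one atom equivalent, THF, −78 → 0 °C) to give lithium [5-(benzyloxy)-2-(ethoxycarbonyl)-3-methoxyphenyl]methanethiolate F9. Any polysulfide is reduced with NaBH4 in EtOH at 0 °C, and acidification with dilute HCl should give ethyl 4-(benzyloxy)-2-methoxy-6-(sulfanylmethyl)benzoate F10. AIBN-initiated thiol–ene addition of F10 to the terminal alkene of 9 (toluene, 70 °C) is anti-Markovnikov and should give 12 directly.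

Further compounds
F1 | step 10 | tert-butyl(dimethyl){[(2S)-oct-7-en-2-yl]oxy}silane | C[C@H](O[Si](C)(C)C(C)(C)C)CCCCC=C
F2 | step 10 | 9-[(7S)-7-{[tert-butyl(dimethyl)silyl]oxy}octyl]-9-borabicyclo[3.3.1]nonane | C[C@H](O[Si](C)(C)C(C)(C)C)CCCCCCB1C2CCCC1CCC2
F3 | step 10 | (7S)-7-{[tert-butyl(dimethyl)silyl]oxy}octan-1-ol | C[C@H](O[Si](C)(C)C(C)(C)C)CCCCCCO
F4 | step 10 | tert-butyl{[(2S)-8-iodooctan-2-yl]oxy}dimethylsilane | C[C@H](O[Si](C)(C)C(C)(C)C)CCCCCCI
F5 | step 10 | ethyl 4-(benzyloxy)-2-[(8S)-8-{[tert-butyl(dimethyl)silyl]oxy}nonyl]-6-methoxybenzoate | CCOC(=O)c1c(CCCCCCC[C@H](C)O[Si](C)(C)C(C)(C)C)cc(OCc2ccccc2)cc1OC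
F6 | step 10 | ethyl 4-(benzyloxy)-2-[(8S)-8-hydroxynonyl]-6-methoxybenzoate | CCOC(=O)c1c(CCCCCCC[C@H](C)O)cc(OCc2ccccc2)cc1OC
F7 | step 10 | 4-(benzyloxy)-2-[(8S)-8-hydroxynonyl]-6-methoxybenzoic acid | OC(=O)c1c(CCCCCCC[C@H](C)O)cc(OCc2ccccc2)cc1OC
F8 | step 16 | 3a,9a-bis-epimer of lasiodiplactone A (syn adduct) | COc1cc2c(c3c1C(=O)O[C@H](C)CCCCCCC3)C[C@@H]1[C@H](C)CO[C@]1(C)O2
F9 | step 3 | lithium [5-(benzyloxy)-2-(ethoxycarbonyl)-3-methoxyphenyl]methanethiolate | CCOC(=O)c1c(C[S-])cc(OCc2ccccc2)cc1OC.[Li+]
F10 | step 3 | ethyl 4-(benzyloxy)-2-methoxy-6-(sulfanylmethyl)benzoate | CCOC(=O)c1c(CS)cc(OCc2ccccc2)cc1OC
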